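## Structural features

The target is a C20 dibromo ether-alcohol in which a tetrahydropyran (ring B: O, C3, C4, C5, C6, C7) and a cyclohexanol (ring A: C10–C15) are joined by the two-carbon linker C8–C9. Ring B carries two fully substituted ether carbons, C3 (methyl, vinyl C1=C2) and C7 (methyl, C8), and a secondary bromide at C6 next to C7. The two methyls are cis across the ring oxygen and the bromide is cis to the C7 methyl (3S,6R,7S). Ring A carries the linker at C10 (R), an axial tertiary hydroxyl with an equatorial methyl at C11 (S), and an equatorial bromide at C14 (R) beside the quaternary C15. Both bromides are neopentyl-like, so they cannot be put in by displacement on a ring, and each is prone to elimination, 1,2-shift or, with a vicinal hydroxyl and base, epoxide closure. The vinyl group tolerates neither ozone nor diimide, and the two stereotriads are too far apart to control one another. The real difficulty is therefore to set each triad on its own and to form two tetrasubstituted C–O carbons and two hindered C–Br bonds stereospecifically. The key step uses the fact that C3 bears oxygen, methyl and a one-carbon arm (C2). Read as CH2OH, that arm is what a C2–C3 epoxide leaves behind when the C7 oxygen opens it at C3, so the O–C3 bond of ring B can be made with inversion after C6–Br and C7 are already in place.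

## Logic of the disconnections

**C1=C2.** The vinyl group of 31 is cut last, giving 30 and, one oxidation level down, 29. The alkene must not be present when the linker is saturated or when ozone is used. The demand on the forward step is a mild methylenation of a non-enolisable aldehyde beside two bromides and a free tertiary alcohol.

**C8–C9.** In 29 (through 28 and 27) the linker is cut as a C8=C9 double bond, giving 12 and 26. This is the only bond whose cleavage separates the two stereotriads. The aldehyde is placed on ring B because C7 is quaternary, so 12 cannot enolise, whereas a C8 carbanion would sit beta to the ring oxygen and gamma to C6–Br. The forward step has to join a beta-branched sulfonyl carbanion to an alpha-quaternary aldehyde, and the alkene must then be reduced without touching C–Br.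

**Oxygen at C2 and C8.** 12 goes back through 11 and 10 to 9 with no skeletal change. The two primary oxygens are told apart because one is free and one is silylated in 9. The demand is orthogonality: benzoate on C2, fluoride-labile silicon on C8.

**O–C3 (key).** 9 is opened at O–C3 to the hydroxy epoxide 8. This removes ring B and the C3 stereocentre in one move and hands C3 to the chiral pool with inversion: 8 has C3 (R), 9 has C3 (S). The forward step needs attack at the tertiary epoxide carbon, clean inversion, and a substrate with one free hydroxyl and no base.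

**O–C2 of the epoxide and C1.** 8 is cut at O–C2 to the primary/tertiary diol 7, and C1 is added back to give the vinyl carbinol 5. The epoxide is made last and under neutral dehydrating conditions, because base would close the C6–C7 bromohydrin and a bromide/Lewis-acid step would not spare a 2,2-disubstituted epoxide. For the same reason the bromide is installed before this epoxide exists, and C8 is silylated once and never reshuffled.

**C6–Br, C6–O/C7–O, C8–O.** 5 goes back to 4 (silyl off), 4 to the epoxy alcohol 3 (C6–Br cut, inversion), 3 to the allylic alcohol 2 (epoxide removed) and 2 to 1 (C8–O removed). The gain is an acyclic, reagent-controlled origin for C6 and C7. The demands are C6-selective bromide delivery and tolerance of the free tertiary vinyl carbinol.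

**C9–S and C11–CH3.** 26 goes back through 25 and 24 to the diol 23 (C9–S cut). 23 is cut at C11–CH3 to the ketone 22, because equatorial methyl delivery past the axial C15 methyl is the reliable way to an axial hydroxyl. 22 comes from 19 via 21 by redox changes only.

**C10–C15, C14–Br, C12–C13.** 19 is cut at C10–C15 to the bromohydrin 18, so that the C14–Br bond predates the ring and is not broken in closing it. 18 goes back to the epoxide 17 (C14–Br cut, inversion), and 17 to 15 and 16 (C12–C13 cut). 15 comes from 13. The demands are regioselective bromide opening at the secondary carbon and ring closure without scrambling C14.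

## Other disconnections considered

**Alternative 1:** The cut is C3–C4 and C6–C7, taking ring B apart into 2,5-dimethylfuran A2 (C3, C7, both methyls, the ring oxygen, and the future C2 and C8 as the furan CH=CH) and a three-carbon vinylcarbenoid from methyl 2-diazobut-3-enoate A3. In the forward step a dirhodium carboxylate catalyst would cyclopropanate A2, and Cope rearrangement of the cis-divinylcyclopropane would give the oxabicyclic diene A1.

- In favour: both tetrasubstituted ether carbons and their cis relationship arise in one catalytic step that can be made enantioselective. Cleaving the etheno bridge would reveal C2 and C8 together, already cis.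
- Against: the ester in A1 sits on the carbon that must become C6–H(Br). The bromide would then have to come from a decarboxylative radical halogenation whose facial outcome beside C7 is not securely controlled. C2 and C8 would emerge as two nearly equivalent carbonyls that must be differentiated.
- Comparison: on structure A1 solves the two quaternary centres more directly than the chosen plan, which is a point where it is better, and it equals the chosen plan in leaving C2 and C8 as oxygenated one-carbon arms. On mechanism the carbenoid cascade is concerted and as reliable for ring construction as the epoxide opening, but it offers nothing for C6, which the chosen plan sets by inversion. On step economy the ring core comes in one step rather than seven, but ester-to-bromide exchange and end differentiation would use up most of that gain.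

**Alternative 2:** The cut is C12–C13 and C14–Br in ring A. In the forward step a copper bromide catalyst with a tripodal pyridylamine ligand would abstract bromine from the bromomethyl ketone A5. The C12 radical would close 6-endo on the terminal alkene carbon, and the C14 radical would take bromine back to give A4.

- In favour: ring and C14–Br are formed in one redox-neutral catalytic step. The ketone arrives with C9 already at the alcohol level, so the reduction and re-oxidation of steps 15 and 16 would fall away; on ring A step count this alternative is better.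
- Against: the 6-endo/5-exo partition is uncertain. C14 would be set by 1,3-induction from C10 in a radical atom transfer, where modest control is expected, whereas steps 11–14 carry C14 over from a reagent-controlled epoxide. A5 is a base-sensitive alpha-bromo ketone, C10 has to be epimerised afterwards, and the benzyl ether must later be removed beside two bromides.
- Comparison: it concerns ring A only, so it competes with steps 11–16 and not with the ring B key step. It equals the chosen plan in convergence (the same union at C8–C9 could follow) and is weaker in stereochemical certainty at C14.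

**Alternative 3:** The cut is O–C7 and C6–Br. The precursor would be the tetrahydrofuran A7, whose ring oxygen is bonded to C3 and C6 and whose tertiary C7 hydroxyl is exocyclic. On activation with a bromide-delivering reagent the ring oxygen would displace the C7 leaving group (inversion) to a bicyclic oxonium ion, and bromide would open it at C6 (inversion) to give A6.

- In favour: C6–Br and ring B would form together, stereospecifically and late. The vinyl group would be kept throughout, so the removal and return of C1 (steps 5, 24, 25) would be unnecessary, which is better step economy on that point. C3 would come from the chiral pool with retention.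
- Against: an activated tertiary hydroxyl tends to ionise or eliminate before it is displaced. Bromide may return to the tertiary C7 instead of C6. The oxonium ion can also open at C3, which is tertiary and allylic. The conditions release acid beside a vinyl group and an enolisable ketone.
- Comparison: it equals the chosen plan in its use of the chiral pool and in relying on an onium opening with inversion. It is shorter, but its regiochemistry depends on three competing openings of one intermediate, whereas the chosen plan fixes C6, C7 and C3 in three separate steps.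

Key step: step 7

Assumption (chemistry): commercial (R)-(−)-linalool is taken as highly but not perfectly enantioenriched; its minor antipode becomes a diastereomer from step 2 on and is removed by chromatography at 4 or 9.

## Route

**Step 1**
Reactants: 1 (R)-(−)-linalool
Product: 2 (2E,6R)-2,6-dimethylocta-2,7-diene-1,6-diol
Conditions: SeO2 (cat.), t-BuOOH, salicylic acid (cat.), CH2Cl2, rt
Reagents that add atoms: tert-butyl hydroperoxide, CC(C)(C)OO
Why: Catalytic selenium dioxide allylic hydroxylation (ene reaction, then [2,3]-shift) should oxidise the (E)-methyl of the trisubstituted alkene; the vinyl group has no allylic hydrogen and the stereocentre is not touched. Stopping short of full conversion limits over-oxidation to the enal.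

**Step 2**
Reactants: 2 (2E,6R)-2,6-dimethylocta-2,7-diene-1,6-diol
Product: 3 (3R)-5-[(2S,3S)-3-(hydroxymethyl)-3-methyloxiran-2-yl]-3-methylpent-1-en-3-ol
Conditions: Ti(OiPr)4 (10 mol%), L-(+)-diisopropyl tartrate (12 mol%), t-BuOOH, 4 Å MS, CH2Cl2, −20 °C
Reagents that add atoms: tert-butyl hydroperoxide, CC(C)(C)OO
Why: Sharpless asymmetric epoxidation: only the primary allylic alcohol is epoxidised at a useful rate, the tertiary vinyl carbinol being far slower. L-(+)-tartrate gives the (2S,3S)-type epoxide from (E)-2-methylalk-2-en-1-ols, so C6 (S) and C7 (S) are reagent-controlled.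

**Step 3**
Reactants: 3 (3R)-5-[(2S,3S)-3-(hydroxymethyl)-3-methyloxiran-2-yl]-3-methylpent-1-en-3-ol
Product: 4 (2S,3R,6R)-3-bromo-2,6-dimethyloct-7-ene-1,2,6-triol
Conditions: BrTi(OiPr)3 (1.5 equiv), CH2Cl2, −20 °C → 0 °C; aqueous work-up
Reagents that add atoms: bromotitanium triisopropoxide, CC(C)O[Ti](Br)(OC(C)C)OC(C)C
Why: Titanium-chelated C3-selective opening of a 2,3-epoxy alcohol: bromide carried by the metal attacks C6, which lies outside the five-membered chelate, with inversion to give C6 (R), while C7 keeps its oxygen. No electrophilic bromine is present, so the vinyl group is spared.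

**Step 4**
Reactants: 4 (2S,3R,6R)-3-bromo-2,6-dimethyloct-7-ene-1,2,6-triol
Product: 5 (3R,6R,7S)-6-bromo-8-[(tert-butyldiphenylsilyl)oxy]-3,7-dimethyloct-1-ene-3,7-diol
Conditions: t-BuPh2SiCl, imidazole, CH2Cl2, 0 °C → rt
Reagents that add atoms: tert-butyldiphenylsilyl chloride, CC(C)(C)[Si](Cl)(c1ccccc1)c1ccccc1
Why: Silylation of the only primary hydroxyl; the two tertiary hydroxyls do not react with this bulky chloride. The group is chosen for its stability to the acid of step 7 and is put on only once.

**Step 5**
Reactants: 5 (3R,6R,7S)-6-bromo-8-[(tert-butyldiphenylsilyl)oxy]-3,7-dimethyloct-1-ene-3,7-diol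
Product: 7 (2R,5R,6S)-5-bromo-7-[(tert-butyldiphenylsilyl)oxy]-2,6-dimethylheptane-1,2,6-triol, via hydroxy aldehyde 6 (not isolated)
Conditions: O3, CH2Cl2/MeOH, −78 °C; then NaBH4, −78 °C → 0 °C
Reagents that add atoms: ozone, [O-][O+]=O
Why: Ozonolysis with reductive work-up: the vinyl group is the only alkene left, C1 is excised and C2 becomes CH2OH. Borohydride at low temperature is not basic enough to close the bromohydrin.

**Step 6**
Reactants: 7 (2R,5R,6S)-5-bromo-7-[(tert-butyldiphenylsilyl)oxy]-2,6-dimethylheptane-1,2,6-triol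
Product: 8 (2S,3R)-3-bromo-1-[(tert-butyldiphenylsilyl)oxy]-2-methyl-5-[(2R)-2-methyloxiran-2-yl]pentan-2-ol
Conditions: PPh3, diisopropyl azodicarboxylate, THF, 0 °C → rt
Reagents that add atoms: none
Why: Mitsunobu cyclodehydration of a 1,2-diol: only the primary C2 hydroxyl forms the oxyphosphonium ion and the adjacent tertiary C3 oxygen closes the three-membered ring, so the C3–O bond is retained and C3 is (R). The medium is neutral, so the C6–C7 bromohydrin, which base would close, is left alone.

**Step 7**
Reactants: 8 (2S,3R)-3-bromo-1-[(tert-butyldiphenylsilyl)oxy]-2-methyl-5-[(2R)-2-methyloxiran-2-yl]pentan-2-ol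
Product: 9 [(2S,5R,6S)-5-bromo-6-{[(tert-butyldiphenylsilyl)oxy]methyl}-2,6-dimethyloxan-2-yl]methanol
Conditions: camphorsulfonic acid (10 mol%), CH2Cl2, 0 °C → rt
Reagents that add atoms: none
Why: Protonation or hydrogen bonding at the epoxide oxygen lengthens the C3–O bond, and the C7 hydroxyl attacks C3 from the rear in a loose SN2-like transition state, so O–C3 forms with inversion and C2 is released as CH2OH. The closest known reaction type is the acid-catalysed intramolecular opening of tri- or 2,2-disubstituted epoxides by hydroxyl groups at the more substituted carbon, as used for polyether tetrahydrofurans and tetrahydropyrans. Ring B closes in the 6-exo-tet mode (O, C7, C6, C5, C4, C3, with the breaking C3–O bond outside the ring). The new stereocentre C3 is controlled by the configuration of the epoxide, which comes unchanged from 1, so (R) in 8 becomes (S) in 9 stereospecifically and not through a conformational preference. Attack at C3 and not C2 is secured by the cationic character of the tertiary carbon and by a six- against a seven-membered ring. Inversion without a free cation is secured by a weak, non-nucleophilic acid in a non-ionising solvent at low temperature. Chemoselectivity is secured because 8 has a single free hydroxyl, an acid-stable silyl ether and no base that could close the bromohydrin.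

**Step 8**
Reactants: 9 [(2S,5R,6S)-5-bromo-6-{[(tert-butyldiphenylsilyl)oxy]methyl}-2,6-dimethyloxan-2-yl]methanol
Product: 10 [(2S,5R,6S)-5-bromo-6-{[(tert-butyldiphenylsilyl)oxy]methyl}-2,6-dimethyloxan-2-yl]methyl benzoate
Conditions: BzCl, pyridine, DMAP (cat.), CH2Cl2, 0 °C → rt
Reagents that add atoms: benzoyl chloride, O=C(Cl)c1ccccc1
Why: Acyl transfer to the neopentyl primary alcohol under nucleophilic catalysis. The benzoate withstands fluoride, oxidation and olefination and is later removed together with the silyl ether on ring A.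

**Step 9**
Reactants: 10 [(2S,5R,6S)-5-bromo-6-{[(tert-butyldiphenylsilyl)oxy]methyl}-2,6-dimethyloxan-2-yl]methyl benzoate
Product: 11 [(2S,5R,6S)-5-bromo-6-(hydroxymethyl)-2,6-dimethyloxan-2-yl]methyl benzoate
Conditions: Bu4NF, AcOH (1:1), THF, rt
Reagents that add atoms: none
Why: Fluoride desilylation buffered with acetic acid, so no free alkoxide can move or cleave the benzoate. The equatorial C6 bromide has no anti-periplanar hydrogen for elimination.

**Step 10**
Reactants: 11 [(2S,5R,6S)-5-bromo-6-(hydroxymethyl)-2,6-dimethyloxan-2-yl]methyl benzoate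
Product: 12 [(2S,5R,6S)-5-bromo-6-formyl-2,6-dimethyloxan-2-yl]methyl benzoate
Conditions: Dess–Martin periodinane, CH2Cl2, rt
Reagents that add atoms: none
Why: Dess–Martin oxidation of the primary alcohol. The aldehyde is attached to the quaternary C7 and cannot enolise or epimerise.

**Step 11**
Reactants: 13 3-methylbut-2-en-1-ol
Product: 15 [(2S)-3,3-dimethyloxiran-2-yl]methyl 4-methylbenzenesulfonate, via epoxy alcohol 14 (not isolated)
Conditions: Ti(OiPr)4 (5 mol%), L-(+)-diisopropyl tartrate (6 mol%), t-BuOOH, 4 Å MS, CH2Cl2, −20 °C; P(OMe)3; then Et3N, DMAP (cat.), TsCl, −10 °C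
Reagents that add atoms: tert-butyl hydroperoxide, CC(C)(C)OO; 4-methylbenzenesulfonyl chloride, Cc1ccc(cc1)S(Cl)(=O)=O
Why: Sharpless asymmetric epoxidation with in situ sulfonylation, used because the small epoxy alcohol is volatile and water-soluble. L-(+)-tartrate gives the (2S) epoxide, which carries the future C14.

**Step 12**
Reactants: 16 methyl acetoacetate; 15 [(2S)-3,3-dimethyloxiran-2-yl]methyl 4-methylbenzenesulfonate
Product: 17 methyl 5-[(2S)-3,3-dimethyloxiran-2-yl]-3-oxopentanoate
Conditions: 16, NaH, THF, 0 °C; n-BuLi, 0 °C; then 15, 0 °C → rt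
Reagents that add atoms: none
Why: Gamma-alkylation of the acetoacetate dianion. Displacement occurs at the primary CH2OTs carbon because the epoxide carbons are secondary-hindered and tertiary, so the stereocentre is not involved and C12–C13 is formed.

**Step 13**
Reactants: 17 methyl 5-[(2S)-3,3-dimethyloxiran-2-yl]-3-oxopentanoate
Product: 18 methyl (6R)-6-bromo-7-hydroxy-7-methyl-3-oxooctanoate
Conditions: Li2NiBr4 (THF solution), THF, 0 °C → rt
Reagents that add atoms: dilithium tetrabromonickelate, [Li+].[Li+].Br[Ni-2](Br)(Br)Br
Why: SN2 opening of a trisubstituted epoxide by soft, weakly acidic bromide at the less substituted carbon, with inversion, should give the (R) secondary bromide and leave the tertiary hydroxyl at C15.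

**Step 14**
Reactants: 18 methyl (6R)-6-bromo-7-hydroxy-7-methyl-3-oxooctanoate
Product: 19 methyl (1R,3R)-3-bromo-2,2-dimethyl-6-oxocyclohexane-1-carboxylate
Conditions: SnCl4 (2 equiv), CH2Cl2, −78 °C → −20 °C
Reagents that add atoms: none
Why: Proposed new method: SnCl4 should ionise the tertiary C15 hydroxyl with assistance from the vicinal bromine, and the resulting bromonium ion is opened at the tertiary carbon by C10 of the tin-chelated keto ester enol through a chair transition state, so C10–C15 forms while the C14–Br bond and its configuration are never broken. The closest known reaction types are the SnCl4-mediated cyclisation of olefinic beta-keto esters through tertiary cations and the stereospecific capture by pi-nucleophiles of bromonium ions generated from beta-bromo tertiary leaving groups. C10 stays epimerisable and should settle with the ester equatorial, cis to bromine.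

**Step 15**
Reactants: 19 methyl (1R,3R)-3-bromo-2,2-dimethyl-6-oxocyclohexane-1-carboxylate
Product: 21 (2S,4R)-4-bromo-2-(hydroxymethyl)-3,3-dimethylcyclohexan-1-ol (both C1 epimers), via hydroxy ester 20 (not isolated)
Conditions: LiBH4, THF/MeOH, 0 °C → rt
Reagents that add atoms: none
Why: Borohydride reduction of the ketone and then of the beta-hydroxy ester gives the 1,3-diol. The carbinol configuration does not matter because it is re-oxidised, and the hindered secondary bromide is inert to borohydride.

**Step 16**
Reactants: 21 (2S,4R)-4-bromo-2-(hydroxymethyl)-3,3-dimethylcyclohexan-1-ol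
Product: 22 (2S,4R)-4-bromo-2-(hydroxymethyl)-3,3-dimethylcyclohexan-1-one
Conditions: NaOCl (aq.), AcOH, 0 °C → rt
Reagents that add atoms: none
Why: Hypochlorite in acetic acid oxidises secondary alcohols in preference to primary ones, giving the beta-hydroxy ketone. C10 is again alpha to a carbonyl and can equilibrate to the equatorial arrangement cis to the C14 bromide.

**Step 17**
Reactants: 22 (2S,4R)-4-bromo-2-(hydroxymethyl)-3,3-dimethylcyclohexan-1-one
Product: 23 (1S,2S,4R)-4-bromo-2-(hydroxymethyl)-1,3,3-trimethylcyclohexan-1-ol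
Conditions: MeMgBr (3.5 equiv), LaCl3·2LiCl (30 mol%), THF, −78 °C → 0 °C
Reagents that add atoms: methylmagnesium bromide, C[Mg]Br
Why: Lanthanide-assisted Grignard addition to an enolisable ketone: the axial C15 methyl blocks the axial trajectory at C11, so methyl enters equatorially and the hydroxyl ends axial, cis to the C10 arm (11S). The first equivalent only deprotonates the primary hydroxyl.

**Step 18**
Reactants: 23 (1S,2S,4R)-4-bromo-2-(hydroxymethyl)-1,3,3-trimethylcyclohexan-1-ol
Product: 24 (1S,2R,4R)-4-bromo-1,3,3-trimethyl-2-{[(1-phenyl-1H-tetrazol-5-yl)sulfanyl]methyl}cyclohexan-1-ol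
Conditions: 1-phenyl-1H-tetrazole-5-thiol, PPh3, diisopropyl azodicarboxylate, THF, 0 °C → rt
Reagents that add atoms: 1-phenyl-1H-tetrazole-5-thiol, Sc1nnnn1-c2ccccc2
Why: Mitsunobu thioetherification at the primary hydroxyl; the tertiary hydroxyl is not activated.

**Step 19**
Reactants: 24 (1S,2R,4R)-4-bromo-1,3,3-trimethyl-2-{[(1-phenyl-1H-tetrazol-5-yl)sulfanyl]methyl}cyclohexan-1-ol
Product: 25 (1S,2R,4R)-4-bromo-1,3,3-trimethyl-2-{[(1-phenyl-1H-tetrazol-5-yl)sulfonyl]methyl}cyclohexan-1-ol
Conditions: (NH4)6Mo7O24·4H2O (10 mol%), 30% H2O2, EtOH, rt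
Reagents that add atoms: hydrogen peroxide, OO
Why: Molybdate-catalysed peroxide oxidation of the sulfide to the sulfone; the tertiary alcohol and the alkyl bromide are inert.

**Step 20**
Reactants: 25 (1S,2R,4R)-4-bromo-1,3,3-trimethyl-2-{[(1-phenyl-1H-tetrazol-5-yl)sulfonyl]methyl}cyclohexan-1-ol
Product: 26 5-({(1R,2S,5R)-5-bromo-2,6,6-trimethyl-2-[(trimethylsilyl)oxy]cyclohexyl}methanesulfonyl)-1-phenyl-1H-tetrazole
Conditions: Me3SiOTf, 2,6-lutidine, CH2Cl2, −78 °C
Reagents that add atoms: trimethylsilyl trifluoromethanesulfonate, C[Si](C)(C)OS(=O)(=O)C(F)(F)F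
Why: Silylation of the hindered tertiary hydroxyl with a silyl triflate, so that no gamma-alkoxide can compete with the sulfonyl carbanion or attack the tetrazole in step 21.

**Step 21**
Reactants: 12 [(2S,5R,6S)-5-bromo-6-formyl-2,6-dimethyloxan-2-yl]methyl benzoate; 26 5-({(1R,2S,5R)-5-bromo-2,6,6-trimethyl-2-[(trimethylsilyl)oxy]cyclohexyl}methanesulfonyl)-1-phenyl-1H-tetrazole
Product: 27 {(2S,5R,6S)-5-bromo-6-[(E)-2-{(1R,2S,5R)-5-bromo-2,6,6-trimethyl-2-[(trimethylsilyl)oxy]cyclohexyl}ethenyl]-2,6-dimethyloxan-2-yl}methyl benzoate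
Conditions: 26, KN(SiMe3)2, DME, −60 °C; then 12, −60 °C → rt
Reagents that add atoms: none
Why: Julia–Kocienski olefination (addition, Smiles rearrangement, loss of sulfur dioxide and tetrazolate) forms C8=C9; the alkene geometry is of no consequence. The aldehyde cannot enolise, and the equatorial C6 bromide is gauche to C7–C8, so a Grob-type fragmentation of the adduct alkoxide is not aligned.

**Step 22**
Reactants: 27 {(2S,5R,6S)-5-bromo-6-[(E)-2-{(1R,2S,5R)-5-bromo-2,6,6-trimethyl-2-[(trimethylsilyl)oxy]cyclohexyl}ethenyl]-2,6-dimethyloxan-2-yl}methyl benzoate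
Product: 28 {(2S,5R,6S)-5-bromo-6-[2-{(1R,2S,5R)-5-bromo-2,6,6-trimethyl-2-[(trimethylsilyl)oxy]cyclohexyl}ethyl]-2,6-dimethyloxan-2-yl}methyl benzoate
Conditions: 2-nitrobenzenesulfonylhydrazide, Et3N, CH2Cl2, rt (repeated charges)
Reagents that add atoms: none
Why: Diimide reduction (concerted syn transfer of two hydrogens) saturates the disubstituted alkene without touching C–Br bonds, the benzoate or the silyl ether. This is why the vinyl group is not yet present.

**Step 23**
Reactants: 28 {(2S,5R,6S)-5-bromo-6-[2-{(1R,2S,5R)-5-bromo-2,6,6-trimethyl-2-[(trimethylsilyl)oxy]cyclohexyl}ethyl]-2,6-dimethyloxan-2-yl}methyl benzoate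
Product: 29 (1S,2R,4R)-4-bromo-2-{2-[(2S,3R,6S)-3-bromo-6-(hydroxymethyl)-2,6-dimethyloxan-2-yl]ethyl}-1,3,3-trimethylcyclohexan-1-ol
Conditions: K2CO3, MeOH, rt
Reagents that add atoms: none
Why: Methanolysis removes the benzoate and the tertiary trimethylsilyl ether in one operation. Neither bromide has a vicinal hydroxyl, so no epoxide can form under this mild base.

**Step 24**
Reactants: 29 (1S,2R,4R)-4-bromo-2-{2-[(2S,3R,6S)-3-bromo-6-(hydroxymethyl)-2,6-dimethyloxan-2-yl]ethyl}-1,3,3-trimethylcyclohexan-1-ol
Product: 30 (2S,5R,6S)-5-bromo-6-{2-[(1R,2S,5R)-5-bromo-2-hydroxy-2,6,6-trimethylcyclohexyl]ethyl}-2,6-dimethyloxane-2-carbaldehyde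
Conditions: Dess–Martin periodinane, CH2Cl2, rt
Reagents that add atoms: none
Why: Dess–Martin oxidation affects only the primary alcohol; the tertiary alcohol cannot be oxidised and the aldehyde on quaternary C3 cannot epimerise.

**Step 25**
Reactants: 30 (2S,5R,6S)-5-bromo-6-{2-[(1R,2S,5R)-5-bromo-2-hydroxy-2,6,6-trimethylcyclohexyl]ethyl}-2,6-dimethyloxane-2-carbaldehyde
Product: 31 (1S,2R,4R)-4-bromo-2-{2-[(2S,3R,6S)-3-bromo-6-ethenyl-2,6-dimethyloxan-2-yl]ethyl}-1,3,3-trimethylcyclohexan-1-ol
Conditions: Ph3PCH3Br, KN(SiMe3)2, THF, 0 °C; then 30, 0 °C → rt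
Reagents that add atoms: methyltriphenylphosphonium bromide, C[P+](c1ccccc1)(c2ccccc2)c3ccccc3.[Br-]
Why: Wittig methylenation restores C1 on a non-enolisable aldehyde; excess ylide covers the free tertiary hydroxyl. Both bromides are equatorial and lack an anti-periplanar hydrogen, so elimination is not expected at this temperature.

## Compound list

1 | (R)-(−)-linalool, (3R)-3,7-dimethylocta-1,6-dien-3-ol | C=C[C@@](O)(C)CCC=C(C)C | starting material
2 | (2E,6R)-2,6-dimethylocta-2,7-diene-1,6-diol | C=C[C@@](O)(C)CC/C=C(\C)CO | intermediate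
3 | (3R)-5-[(2S,3S)-3-(hydroxymethyl)-3-methyloxiran-2-yl]-3-methylpent-1-en-3-ol | C=C[C@@](O)(C)CC[C@@H]1O[C@@]1(C)CO | intermediate
4 | (2S,3R,6R)-3-bromo-2,6-dimethyloct-7-ene-1,2,6-triol | C=C[C@@](O)(C)CC[C@@H](Br)[C@@](C)(O)CO | intermediate
5 | (3R,6R,7S)-6-bromo-8-[(tert-butyldiphenylsilyl)oxy]-3,7-dimethyloct-1-ene-3,7-diol | C=C[C@@](O)(C)CC[C@@H](Br)[C@@](C)(O)CO[Si](c1ccccc1)(c2ccccc2)C(C)(C)C | intermediate
6 | (2R,5R,6S)-5-bromo-7-[(tert-butyldiphenylsilyl)oxy]-2,6-dihydroxy-2,6-dimethylheptanal | O=C[C@@](O)(C)CC[C@@H](Br)[C@@](C)(O)CO[Si](c1ccccc1)(c2ccccc2)C(C)(C)C | intermediate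
7 | (2R,5R,6S)-5-bromo-7-[(tert-butyldiphenylsilyl)oxy]-2,6-dimethylheptane-1,2,6-triol | OC[C@@](O)(C)CC[C@@H](Br)[C@@](C)(O)CO[Si](c1ccccc1)(c2ccccc2)C(C)(C)C | intermediate
8 | (2S,3R)-3-bromo-1-[(tert-butyldiphenylsilyl)oxy]-2-methyl-5-[(2R)-2-methyloxiran-2-yl]pentan-2-ol | C1O[C@]1(C)CC[C@@H](Br)[C@@](C)(O)CO[Si](c2ccccc2)(c3ccccc3)C(C)(C)C | intermediate
9 | [(2S,5R,6S)-5-bromo-6-{[(tert-butyldiphenylsilyl)oxy]methyl}-2,6-dimethyloxan-2-yl]methanol | OC[C@]1(C)CC[C@@H](Br)[C@](C)(CO[Si](c2ccccc2)(c3ccccc3)C(C)(C)C)O1 | intermediate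
10 | [(2S,5R,6S)-5-bromo-6-{[(tert-butyldiphenylsilyl)oxy]methyl}-2,6-dimethyloxan-2-yl]methyl benzoate | O=C(OC[C@]1(C)CC[C@@H](Br)[C@](C)(CO[Si](c2ccccc2)(c3ccccc3)C(C)(C)C)O1)c4ccccc4 | intermediate
11 | [(2S,5R,6S)-5-bromo-6-(hydroxymethyl)-2,6-dimethyloxan-2-yl]methyl benzoate | O=C(OC[C@]1(C)CC[C@@H](Br)[C@](C)(CO)O1)c2ccccc2 | intermediate
12 | [(2S,5R,6S)-5-bromo-6-formyl-2,6-dimethyloxan-2-yl]methyl benzoate | O=C(OC[C@]1(C)CC[C@@H](Br)[C@](C)(C=O)O1)c2ccccc2 | intermediate
13 | 3-methylbut-2-en-1-ol | CC(C)=CCO | starting material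
14 | [(2S)-3,3-dimethyloxiran-2-yl]methanol | OC[C@@H]1OC1(C)C | intermediate
15 | [(2S)-3,3-dimethyloxiran-2-yl]methyl 4-methylbenzenesulfonate | Cc1ccc(cc1)S(=O)(=O)OC[C@@H]2OC2(C)C | intermediate
16 | methyl acetoacetate, methyl 3-oxobutanoate | COC(=O)CC(C)=O | starting material
17 | methyl 5-[(2S)-3,3-dimethyloxiran-2-yl]-3-oxopentanoate | COC(=O)CC(=O)CC[C@@H]1OC1(C)C | intermediate
18 | methyl (6R)-6-bromo-7-hydroxy-7-methyl-3-oxooctanoate | COC(=O)CC(=O)CC[C@@H](Br)C(C)(C)O | intermediate
19 | methyl (1R,3R)-3-bromo-2,2-dimethyl-6-oxocyclohexane-1-carboxylate | COC(=O)[C@@H]1C(C)(C)[C@H](Br)CCC1=O | intermediate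
20 | methyl (1R,3R)-3-bromo-6-hydroxy-2,2-dimethylcyclohexane-1-carboxylate (both C6 epimers) | COC(=O)[C@@H]1C(C)(C)[C@H](Br)CCC1O | intermediate
21 | (2S,4R)-4-bromo-2-(hydroxymethyl)-3,3-dimethylcyclohexan-1-ol (both C1 epimers) | OC[C@@H]1C(C)(C)[C@H](Br)CCC1O | intermediate
22 | (2S,4R)-4-bromo-2-(hydroxymethyl)-3,3-dimethylcyclohexan-1-one | OC[C@@H]1C(C)(C)[C@H](Br)CCC1=O | intermediate
23 | (1S,2S,4R)-4-bromo-2-(hydroxymethyl)-1,3,3-trimethylcyclohexan-1-ol | OC[C@@H]1C(C)(C)[C@H](Br)CC[C@]1(C)O | intermediate
24 | (1S,2R,4R)-4-bromo-1,3,3-trimethyl-2-{[(1-phenyl-1H-tetrazol-5-yl)sulfanyl]methyl}cyclohexan-1-ol | c1ccccc1-n2nnnc2SC[C@@H]3C(C)(C)[C@H](Br)CC[C@]3(C)O | intermediate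
25 | (1S,2R,4R)-4-bromo-1,3,3-trimethyl-2-{[(1-phenyl-1H-tetrazol-5-yl)sulfonyl]methyl}cyclohexan-1-ol | c1ccccc1-n2nnnc2S(=O)(=O)C[C@@H]3C(C)(C)[C@H](Br)CC[C@]3(C)O | intermediate
26 | 5-({(1R,2S,5R)-5-bromo-2,6,6-trimethyl-2-[(trimethylsilyl)oxy]cyclohexyl}methanesulfonyl)-1-phenyl-1H-tetrazole | c1ccccc1-n2nnnc2S(=O)(=O)C[C@@H]3C(C)(C)[C@H](Br)CC[C@]3(C)O[Si](C)(C)C | intermediate
27 | {(2S,5R,6S)-5-bromo-6-[(E)-2-{(1R,2S,5R)-5-bromo-2,6,6-trimethyl-2-[(trimethylsilyl)oxy]cyclohexyl}ethenyl]-2,6-dimethyloxan-2-yl}methyl benzoate | O=C(OC[C@]1(C)CC[C@@H](Br)[C@](C)(/C=C/[C@@H]2C(C)(C)[C@H](Br)CC[C@]2(C)O[Si](C)(C)C)O1)c3ccccc3 | intermediate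
28 | {(2S,5R,6S)-5-bromo-6-[2-{(1R,2S,5R)-5-bromo-2,6,6-trimethyl-2-[(trimethylsilyl)oxy]cyclohexyl}ethyl]-2,6-dimethyloxan-2-yl}methyl benzoate | O=C(OC[C@]1(C)CC[C@@H](Br)[C@](C)(CC[C@@H]2C(C)(C)[C@H](Br)CC[C@]2(C)O[Si](C)(C)C)O1)c3ccccc3 | intermediate
29 | (1S,2R,4R)-4-bromo-2-{2-[(2S,3R,6S)-3-bromo-6-(hydroxymethyl)-2,6-dimethyloxan-2-yl]ethyl}-1,3,3-trimethylcyclohexan-1-ol | OC[C@]1(C)CC[C@@H](Br)[C@](C)(CC[C@@H]2C(C)(C)[C@H](Br)CC[C@]2(C)O)O1 | intermediate
30 | (2S,5R,6S)-5-bromo-6-{2-[(1R,2S,5R)-5-bromo-2-hydroxy-2,6,6-trimethylcyclohexyl]ethyl}-2,6-dimethyloxane-2-carbaldehyde | O=C[C@]1(C)CC[C@@H](Br)[C@](C)(CC[C@@H]2C(C)(C)[C@H](Br)CC[C@]2(C)O)O1 | intermediate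
31 | (1S,2R,4R)-4-bromo-2-{2-[(2S,3R,6S)-3-bromo-6-ethenyl-2,6-dimethyloxan-2-yl]ethyl}-1,3,3-trimethylcyclohexan-1-ol | C=C[C@]1(C)CC[C@@H](Br)[C@](C)(CC[C@@H]2C(C)(C)[C@H](Br)CC[C@]2(C)O)O1 | target

## Step count and least certain steps

Total step count: 25 (steps 1–10 for ring B, steps 11–20 for ring A, steps 21–25 for union and end game). Longest linear sequence: 15 steps (1 → 31 through steps 1–10 and 21–25; the branch 13 → 31 through steps 11–25 is equally long).

**Step 14 (Proposed new method).** The ring closure may lose to other fates of the cation: O-alkylation by the enol oxygen to a dihydropyran, 1,2-hydride shift or proton loss to an allylic bromide, or chloride capture. The bromonium ion competes with a poorly stabilised open cation, and the enol must approach a fully substituted carbon. The fallback uses the known halonium-induced carbocyclisation of alkenyl 1,3-dicarbonyl compounds, in racemic form. It sets out from 16, whose dianion is alkylated with prenyl bromide to give methyl 7-methyl-3-oxooct-6-enoate F1. Treatment of F1 with Et2SBr·SbCl5Br (MeNO2, −25 °C) should close the same ring through a bromonium ion formed directly on the alkene, giving 19 together with its mirror image methyl (1S,3S)-3-bromo-2,2-dimethyl-6-oxocyclohexane-1-carboxylate F2. The enantiomers are parted by preparative chromatography on a chiral stationary phase, and the route is rejoined at 19.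

**Step 7 (key step).** Ionisation may run ahead of ring closure, because the tertiary hydroxyl is hindered and inductively deactivated by the vicinal bromine and silyloxymethyl group. That would cost configuration at C3 or lead to hydride shift to an aldehyde (Meinwald rearrangement) or to intermolecular opening. The fallback changes the nucleophile and the mode of activation. It sets out from 8, which is silylated with N-(trimethylsilyl)imidazole to the C7 trimethylsilyl ether of 8, F3. Catalytic Me3SiOTf in CH2Cl2 at −78 °C should then let the ether oxygen open the silyl-activated epoxide at C3 with transfer of silicon to the C2 oxygen, giving the C2 trimethylsilyl ether of 9, F4. Methanolysis (K2CO3, MeOH) returns the route to 9.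

**Step 3.** Bromide may attack the tertiary C7, since the electronic bias of a 2-methyl epoxy alcohol opposes the chelate bias. The free C3 hydroxyl may close an oxolane on C6, and the tertiary vinyl carbinol may ionise under the Lewis acid. The fallback gives up chelation. It sets out from 3, which is silylated (t-BuPh2SiCl, imidazole) to (3R)-5-[(2S,3S)-3-{[(tert-butyldiphenylsilyl)oxy]methyl}-3-methyloxiran-2-yl]-3-methylpent-1-en-3-ol F5. Li2NiBr4 in THF should then open F5 by SN2 at the less hindered C6, whose neighbour C7 is deactivated toward ionisation by the silyloxymethyl group, and the route is rejoined at 5.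

**Step 13.** Bromide may enter at the tertiary carbon, because a trisubstituted epoxide carries more positive charge there, and the keto ester may bind nickel and release acid that worsens this. The fallback avoids the epoxide. It sets out from 13, which is subjected to catalytic enantioselective bromochlorination of the allylic alcohol (ClTi(OiPr)3, N-bromosuccinimide, chiral Schiff-base ligand) to give (2R)-2-bromo-3-chloro-3-methylbutan-1-ol F6. Triflation (Tf2O, 2,6-lutidine) gives (2R)-2-bromo-3-chloro-3-methylbutyl trifluoromethanesulfonate F7, which alkylates the dianion of 16 to methyl (6R)-6-bromo-7-chloro-7-methyl-3-oxooctanoate F8. Under the conditions of step 14 the tertiary chloride of F8 ionises in place of the hydroxyl, and the route is rejoined at 19.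

**Step 21.** Addition of a beta-branched sulfonyl carbanion, flanked by two quaternary carbons, to an alpha-quaternary aldehyde may be too slow, leaving time for decomposition of the metalated sulfone or attack on the benzoate. The fallback uses a more nucleophilic phosphorus ylide on a different fragment. It sets out from 23, which is converted (I2, PPh3, imidazole) to (1S,2R,4R)-4-bromo-2-(iodomethyl)-1,3,3-trimethylcyclohexan-1-ol F9 and then (PPh3, MeCN, 80 °C) to {[(1R,2S,5R)-5-bromo-2-hydroxy-2,6,6-trimethylcyclohexyl]methyl}triphenylphosphonium iodide F10. Two equivalents of KN(SiMe3)2 and then 12 should give {(2S,5R,6S)-5-bromo-6-[(Z)-2-{(1R,2S,5R)-5-bromo-2-hydroxy-2,6,6-trimethylcyclohexyl}ethenyl]-2,6-dimethyloxan-2-yl}methyl benzoate F11, a Z-alkene that diimide reduces more readily than 27. Reduction under the conditions of step 22 gives {(2S,5R,6S)-5-bromo-6-[2-{(1R,2S,5R)-5-bromo-2-hydroxy-2,6,6-trimethylcyclohexyl}ethyl]-2,6-dimethyloxan-2-yl}methyl benzoate F12, and methanolysis as in step 23 rejoins the route at 29.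

## Further compounds

F1 | step 14 | methyl 7-methyl-3-oxooct-6-enoate | COC(=O)CC(=O)CCC=C(C)C
F2 | step 14 | methyl (1S,3S)-3-bromo-2,2-dimethyl-6-oxocyclohexane-1-carboxylate | COC(=O)[C@H]1C(C)(C)[C@@H](Br)CCC1=O
F3 | step 7 | {[(2S,3R)-3-bromo-1-[(tert-butyldiphenylsilyl)oxy]-2-methyl-5-[(2R)-2-methyloxiran-2-yl]pentan-2-yl]oxy}trimethylsilane | C1O[C@]1(C)CC[C@@H](Br)[C@@](C)(O[Si](C)(C)C)CO[Si](c2ccccc2)(c3ccccc3)C(C)(C)C
F4 | step 7 | {[(2S,5R,6S)-5-bromo-6-{[(tert-butyldiphenylsilyl)oxy]methyl}-2,6-dimethyloxan-2-yl]methoxy}trimethylsilane | C[Si](C)(C)OC[C@]1(C)CC[C@@H](Br)[C@](C)(CO[Si](c2ccccc2)(c3ccccc3)C(C)(C)C)O1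
F5 | step 3 | (3R)-5-[(2S,3S)-3-{[(tert-butyldiphenylsilyl)oxy]methyl}-3-methyloxiran-2-yl]-3-methylpent-1-en-3-ol | C=C[C@@](O)(C)CC[C@@H]1O[C@@]1(C)CO[Si](c2ccccc2)(c3ccccc3)C(C)(C)C
F6 | step 13 | (2R)-2-bromo-3-chloro-3-methylbutan-1-ol | OC[C@@H](Br)C(C)(C)Cl
F7 | step 13 | (2R)-2-bromo-3-chloro-3-methylbutyl trifluoromethanesulfonate | FC(F)(F)S(=O)(=O)OC[C@@H](Br)C(C)(C)Cl
F8 | step 13 | methyl (6R)-6-bromo-7-chloro-7-methyl-3-oxooctanoate | COC(=O)CC(=O)CC[C@@H](Br)C(C)(C)Cl
F9 | step 21 | (1S,2R,4R)-4-bromo-2-(iodomethyl)-1,3,3-trimethylcyclohexan-1-ol | IC[C@@H]1C(C)(C)[C@H](Br)CC[C@]1(C)O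
F10 | step 21 | {[(1R,2S,5R)-5-bromo-2-hydroxy-2,6,6-trimethylcyclohexyl]methyl}triphenylphosphonium iodide | c1ccccc1[P+](c2ccccc2)(c3ccccc3)C[C@@H]4C(C)(C)[C@H](Br)CC[C@]4(C)O.[I-]
F11 | step 21 | {(2S,5R,6S)-5-bromo-6-[(Z)-2-{(1R,2S,5R)-5-bromo-2-hydroxy-2,6,6-trimethylcyclohexyl}ethenyl]-2,6-dimethyloxan-2-yl}methyl benzoate | O=C(OC[C@]1(C)CC[C@@H](Br)[C@](C)(/C=C\[C@@H]2C(C)(C)[C@H](Br)CC[C@]2(C)O)O1)c3ccccc3
F12 | step 21 | {(2S,5R,6S)-5-bromo-6-[2-{(1R,2S,5R)-5-bromo-2-hydroxy-2,6,6-trimethylcyclohexyl}ethyl]-2,6-dimethyloxan-2-yl}methyl benzoate | O=C(OC[C@]1(C)CC[C@@H](Br)[C@](C)(CC[C@@H]2C(C)(C)[C@H](Br)CC[C@]2(C)O)O1)c3ccccc3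
A1 | alternative 1 | methyl (1S,5S)-1,5-dimethyl-8-oxabicyclo[3.2.1]octa-2,6-diene-2-carboxylate | C[C@]12CC=C(C(=O)OC)[C@](C)(C=C1)O2
A2 | alternative 1 | 2,5-dimethylfuran | Cc1ccc(C)o1
A3 | alternative 1 | methyl 2-diazobut-3-enoate | COC(=O)C(=[N+]=[N-])C=C
A4 | alternative 2 | (2R,4R)-2-[(benzyloxy)methyl]-4-bromo-3,3-dimethylcyclohexan-1-one | c1ccccc1COC[C@H]2C(C)(C)[C@H](Br)CCC2=O
A5 | alternative 2 | (3R)-3-[(benzyloxy)methyl]-1-bromo-4,4-dimethylhex-5-en-2-one | BrCC(=O)[C@@H](COCc1ccccc1)C(C)(C)C=C
A6 | alternative 3 | (2R,4R)-4-bromo-2-{2-[(2S,3R,6S)-3-bromo-6-ethenyl-2,6-dimethyloxan-2-yl]ethyl}-3,3-dimethylcyclohexan-1-one | C=C[C@]1(C)CC[C@@H](Br)[C@](C)(CC[C@@H]2C(C)(C)[C@H](Br)CCC2=O)O1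
A7 | alternative 3 | (2R,4R)-4-bromo-2-{(3R)-3-[(2S,5S)-5-ethenyl-5-methyloxolan-2-yl]-3-hydroxybutyl}-3,3-dimethylcyclohexan-1-one | C=C[C@]1(C)CC[C@H](O1)[C@](C)(O)CC[C@@H]2C(C)(C)[C@H](Br)CCC2=O
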